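**Retrosynthetic overview**
- The butenolide (3-methyltetronic acid) ring is closed last, at its C3–C4 bond, by intramolecular Claisen condensation of an acyclic α-propanoyloxy ester. The furan ring is bought.
- Key disconnection: the bond between ring carbon C5 and the exocyclic CH2. It is made by light-driven radical hydroalkylation in a flavin-dependent ene-reductase, joining a racemic α-chloro-α-propanoyloxy ester with an achiral furanyl tetraene and setting C5 and the methyl-bearing carbon together.
- Enabling feature: C5 lies between ring oxygen O1 and the carboxyl-level carbon C4, so with the C3–C4 bond opened it is the α-carbon of an O-acyl glycolate and forms an α-acyloxy-α-ester radical easily. The adjacent CH2–CH(CH3) unit is the anti-Markovnikov hydro-adduct of an isopropenyl end group, the only 1,1-disubstituted alkene of the polyene.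
- The tetraene comes from (E)-geranylacetone by allylic oxidation, methylenation, bromination and copper-catalysed coupling with a 2-(furan-3-yl)ethyl Grignard reagent.
- The chloro ester comes from ethyl glyoxylate and propanoyl chloride.

Key step: step 7

Remark: 2-(furan-3-yl)ethanol and isomerically pure (E)-geranylacetone are taken as purchasable, and the ene-reductase of step 7 is given by class because the variant is to be chosen from a screening panel.

**Step 1**
Reactants: 1 (E)-geranylacetone [(5E)-6,10-dimethylundeca-5,9-dien-2-one]
Product: 2 (5E,9E)-11-hydroxy-6,10-dimethylundeca-5,9-dien-2-one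
Conditions: SeO2 (0.3 equiv), t-BuOOH (3 equiv), salicylic acid (cat.), CH2Cl2, 0 °C to rt
Reagents that add atoms: selenium dioxide, O=[Se]=O (catalytic oxygen carrier); tert-butyl hydroperoxide, CC(C)(C)OO (terminal oxidant)
Why: Catalytic SeO2/t-BuOOH allylic oxidation (ene reaction followed by [2,3]-sigmatropic shift) should attack the (E)-methyl group of the terminal, most accessible trisubstituted alkene and give the (E)-allylic alcohol, while the methyl ketone is inert at room temperature.

**Step 2**
Reactants: 2 (5E,9E)-11-hydroxy-6,10-dimethylundeca-5,9-dien-2-one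
Product: 3 (2E,6E)-2,6,10-trimethylundeca-2,6,10-trien-1-ol
Conditions: Ph3PCH3Br (2.5 equiv), KOtBu (2.4 equiv), THF, 0 °C to rt
Reagents that add atoms: methyltriphenylphosphonium bromide, C[P+](c1ccccc1)(c1ccccc1)c1ccccc1.[Br-]
Why: Wittig methylenation of the methyl ketone installs the isopropenyl terminus, the excess ylide covering the free hydroxyl as its alkoxide and leaving the trisubstituted alkenes untouched.

**Step 3**
Reactants: 3 (2E,6E)-2,6,10-trimethylundeca-2,6,10-trien-1-ol
Product: 4 (2E,6E)-1-bromo-2,6,10-trimethylundeca-2,6,10-triene
Conditions: CBr4, PPh3, CH2Cl2, 0 °C; used directly after a short silica plug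
Reagents that add atoms: carbon tetrabromide, BrC(Br)(Br)Br
Why: Appel bromination of the primary allylic alcohol proceeds by SN2 displacement of the alkoxyphosphonium ion without allylic shift, so the (E) geometry should be kept.

**Step 4**
Reactants: 5 2-(furan-3-yl)ethanol
Product: 6 3-(2-bromoethyl)furan
Conditions: CBr4, PPh3, CH2Cl2, 0 °C
Reagents that add atoms: carbon tetrabromide, BrC(Br)(Br)Br
Why: Appel bromination under neutral conditions converts the primary alcohol into the bromide and spares the acid-sensitive furan.

**Step 5**
Reactants: 6 3-(2-bromoethyl)furan; 4 (2E,6E)-1-bromo-2,6,10-trimethylundeca-2,6,10-triene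
Product: 8 3-[(4E,8E)-4,8,12-trimethyltrideca-4,8,12-trien-1-yl]furan, via [2-(furan-3-yl)ethyl]magnesium bromide 7 (not isolated)
Conditions: Mg turnings, THF, rt; then 4, Li2CuCl4 (5 mol%), THF, −78 to 0 °C
Reagents that add atoms: none
Why: Copper-catalysed Grignard–allylic bromide cross-coupling (Kochi conditions) should substitute at the primary allylic carbon in the SN2 sense with retention of the (E)-alkene, and the isopropenyl group is inert to the reagent.

**Step 6**
Reactants: 9 ethyl glyoxylate (freshly cracked monomer)
Product: 10 ethyl 2-chloro-2-(propanoyloxy)acetate (racemic)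
Conditions: propanoyl chloride, ZnCl2 (2 mol%), CH2Cl2, 0 °C to rt; short-path distillation
Reagents that add atoms: propanoyl chloride, CCC(=O)Cl
Why: Lewis acid-catalysed addition of an acyl chloride across an aldehyde C=O (1-chloroalkyl ester formation) is favoured for the electron-poor glyoxylate, and the racemic product is all that step 7 requires.

**Step 7**
Reactants: 8 3-[(4E,8E)-4,8,12-trimethyltrideca-4,8,12-trien-1-yl]furan; 10 ethyl 2-chloro-2-(propanoyloxy)acetate
Product: 11 ethyl (2R,4R,7E,11E)-15-(furan-3-yl)-4,8,12-trimethyl-2-(propanoyloxy)pentadeca-7,11-dienoate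
Conditions: purified flavin-dependent ene-reductase (old yellow enzyme family, variant from panel screening, first candidate a GluER-T36A-type enzyme), NADP+ (cat.), glucose, glucose dehydrogenase, potassium phosphate buffer pH 7.0, 15% DMSO, cyan LEDs (about 500 nm), N2, 25 °C; 10 (3 equiv) added in portions
Reagents that add atoms: none
Why: Proposed new method: the ester carbonyl of 10 is held by the hydrogen-bond donor pair above the reduced flavin of the ene-reductase, light excites the enzyme-templated charge-transfer complex, one electron passes to the C–Cl bond, chloride leaves, and the planar α-acyloxy-α-ester radical (the future ring carbon C5) adds to the unsubstituted CH2 terminus of the isopropenyl group of 8, after which the tertiary radical takes a hydrogen atom from N5–H of the flavin semiquinone and NADPH (recycled by glucose and glucose dehydrogenase) returns the flavin to its hydroquinone. The closest known reaction type is the photoenzymatic intermolecular hydroalkylation of 1,1-disubstituted alkenes with α-halo carbonyl compounds by flavin-dependent ene-reductases, where the γ-centre is set by hydrogen atom transfer, together with the coupling of α,α-dichloroamides, where the α-centre is set in the C–C bond-forming event; new here are the α-acyloxy-α-chloro ester as radical source and control of both centres of a 1,3-pair on a long isoprenoid alkene. No ring is closed in this step. The centre at C2 of 11 should be set by the enzyme, which exposes one face of the bound radical to the alkene so that both enantiomers of 10 converge, and the centre at C4 by delivery of the hydrogen atom from the flavin to one face of the tertiary radical, the variant giving the (2R,4R) isomer being picked from a panel of stereocomplementary ene-reductases. The step needs site selectivity for the isopropenyl group over the two trisubstituted alkenes and the furan, which the substrate secures because that group offers the only unhindered CH2= terminus and leads to a tertiary radical, while the active site admits only the chain end next to the flavin.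

**Step 8**
Reactants: 11 ethyl (2R,4R,7E,11E)-15-(furan-3-yl)-4,8,12-trimethyl-2-(propanoyloxy)pentadeca-7,11-dienoate
Product: 12 (5R)-5-[(2R,5E,9E)-13-(furan-3-yl)-2,6,10-trimethyltrideca-5,9-dien-1-yl]-4-hydroxy-3-methylfuran-2(5H)-one
Conditions: LiN(SiMe3)2 (2.2 equiv), THF, −78 to 0 °C (11 added to the base); then cold 0.5 M HCl to pH 3
Reagents that add atoms: none
Why: Intramolecular Claisen (Dieckmann-type) condensation of an α-acyloxy ester, the established route to 3-alkyltetronic acids, closes the butenolide ring 5-exo-trig from the propanoate lithium enolate onto the ethyl ester, is made irreversible by formation of the tetronate anion, and should carry both stereocentres of 11 into 12 unchanged because the hindered amide base at −78 °C deprotonates the propanoate CH2 in preference to the α-acyloxy carbon.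

**Compound list**
1 | (E)-geranylacetone, (5E)-6,10-dimethylundeca-5,9-dien-2-one | CC(=O)CC/C=C(\C)CCC=C(C)C | starting material
2 | (5E,9E)-11-hydroxy-6,10-dimethylundeca-5,9-dien-2-one | CC(=O)CC/C=C(\C)CC/C=C(\C)CO | intermediate
3 | (2E,6E)-2,6,10-trimethylundeca-2,6,10-trien-1-ol | C=C(C)CC/C=C(\C)CC/C=C(\C)CO | intermediate
4 | (2E,6E)-1-bromo-2,6,10-trimethylundeca-2,6,10-triene | C=C(C)CC/C=C(\C)CC/C=C(\C)CBr | intermediate
5 | 2-(furan-3-yl)ethanol | OCCc1ccoc1 | starting material
6 | 3-(2-bromoethyl)furan | BrCCc1ccoc1 | intermediate
7 | [2-(furan-3-yl)ethyl]magnesium bromide | Br[Mg]CCc1ccoc1 | intermediate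
8 | 3-[(4E,8E)-4,8,12-trimethyltrideca-4,8,12-trien-1-yl]furan | C=C(C)CC/C=C(\C)CC/C=C(\C)CCCc1ccoc1 | intermediate
9 | ethyl glyoxylate (ethyl 2-oxoacetate) | CCOC(=O)C=O | starting material
10 | ethyl 2-chloro-2-(propanoyloxy)acetate, racemic | CCOC(=O)C(Cl)OC(=O)CC | intermediate
11 | ethyl (2R,4R,7E,11E)-15-(furan-3-yl)-4,8,12-trimethyl-2-(propanoyloxy)pentadeca-7,11-dienoate | CCOC(=O)[C@H](OC(=O)CC)C[C@H](C)CC/C=C(\C)CC/C=C(\C)CCCc1ccoc1 | intermediate
12 | (5R)-5-[(2R,5E,9E)-13-(furan-3-yl)-2,6,10-trimethyltrideca-5,9-dien-1-yl]-4-hydroxy-3-methylfuran-2(5H)-one | CC1=C(O)[C@@H](C[C@H](C)CC/C=C(\C)CC/C=C(\C)CCCc2ccoc2)OC1=O | target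

Total step count: 8. Longest linear sequence: 6 steps (steps 1, 2, 3, 5, 7, 8, from 1 to 12).

**Steps most likely to fail**

Step 7 (proposed new method). The radical formed in the active site may be reduced to the dechlorinated ester before it meets the alkene. Compound 10 may hydrolyse or alkylate the protein in buffer. The radical may add to the furan or to a trisubstituted alkene, or face control at one of the two new centres may be poor. The fallback uses known reactions only, sets out from 8 and 9 and comes back at 11.
- An asymmetric glyoxylate–ene reaction of 8 with 9 (catalyst from (R)-BINOL and TiCl2(OiPr)2, 4 Å molecular sieves, CH2Cl2, −30 °C) forms the same C–C bond at the isopropenyl CH2 under catalyst control. It should give ethyl (2R,7E,11E)-15-(furan-3-yl)-2-hydroxy-8,12-dimethyl-4-methylidenepentadeca-7,11-dienoate F1; any 4-ene double-bond isomer carries the same skeleton.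
- Homoallylic-hydroxyl-directed hydrogenation with Ru(OAc)2(BINAP) (ligand enantiomer chosen for the 4R product), H2, MeOH should leave the remote trisubstituted alkenes and the furan alone. It should give ethyl (2R,4R,7E,11E)-15-(furan-3-yl)-2-hydroxy-4,8,12-trimethylpentadeca-7,11-dienoate F2.
- Propanoyl chloride, pyridine, DMAP (cat.), CH2Cl2, 0 °C then gives 11.

Step 8. The amide base may remove the proton at the α-acyloxy carbon instead of a propanoate proton, which would cause epimerisation at that centre or an O-to-C acyl shift. The fallback sets out from 11 and comes back at 12, closing the ring by lactonisation instead of C-acylation.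
- K2CO3, EtOH, 0 °C removes the propanoate and gives ethyl (2R,4R,7E,11E)-15-(furan-3-yl)-2-hydroxy-4,8,12-trimethylpentadeca-7,11-dienoate F2.
- TBSCl, imidazole, DMF gives ethyl (2R,4R,7E,11E)-2-{[tert-butyl(dimethyl)silyl]oxy}-15-(furan-3-yl)-4,8,12-trimethylpentadeca-7,11-dienoate F3.
- Crossed Claisen condensation with excess lithium enolate of ethyl propanoate (LiN(iPr)2, THF, −78 °C) gives ethyl (4R,6R,9E,13E)-4-{[tert-butyl(dimethyl)silyl]oxy}-17-(furan-3-yl)-2,6,10,14-tetramethyl-3-oxoheptadeca-9,13-dienoate F4 as both C2 epimers.
- Bu4NF, THF, 0 °C frees the hydroxyl, which should lactonise onto the ethyl ester and give 12.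

Step 5. Allylic transposition (SN2' attack) may occur in the copper-catalysed substitution, along with Wurtz-type homocoupling of 4 or loss of the Grignard reagent by elimination. The fallback sets out from 6 and 4 and comes back at 8, using sulfone-anion alkylation and reductive desulfonylation.
- PhSO2Na, DMF, rt converts 6 into 3-[2-(benzenesulfonyl)ethyl]furan F5.
- n-BuLi (1.0 equiv), THF, −78 °C, then 4, gives 3-[(4E,8E)-2-(benzenesulfonyl)-4,8,12-trimethyltrideca-4,8,12-trien-1-yl]furan F6. The soft carbanion should substitute at the primary allylic carbon, and the new sulfonyl-bearing centre is racemic, which has no consequence.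
- Sodium amalgam (Na/Hg), Na2HPO4, MeOH, −20 °C removes the sulfonyl group. It is not allylic, so no double bond can move, and 8 is returned.

**Further compounds**
F1 | step 7 | ethyl (2R,7E,11E)-15-(furan-3-yl)-2-hydroxy-8,12-dimethyl-4-methylidenepentadeca-7,11-dienoate | CCOC(=O)[C@H](O)CC(=C)CC/C=C(\C)CC/C=C(\C)CCCc1ccoc1
F2 | step 7 | ethyl (2R,4R,7E,11E)-15-(furan-3-yl)-2-hydroxy-4,8,12-trimethylpentadeca-7,11-dienoate | CCOC(=O)[C@H](O)C[C@H](C)CC/C=C(\C)CC/C=C(\C)CCCc1ccoc1
F3 | step 8 | ethyl (2R,4R,7E,11E)-2-{[tert-butyl(dimethyl)silyl]oxy}-15-(furan-3-yl)-4,8,12-trimethylpentadeca-7,11-dienoate | CCOC(=O)[C@H](O[Si](C)(C)C(C)(C)C)C[C@H](C)CC/C=C(\C)CC/C=C(\C)CCCc1ccoc1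
F4 | step 8 | ethyl (4R,6R,9E,13E)-4-{[tert-butyl(dimethyl)silyl]oxy}-17-(furan-3-yl)-2,6,10,14-tetramethyl-3-oxoheptadeca-9,13-dienoate (both C2 epimers) | CCOC(=O)C(C)C(=O)[C@H](O[Si](C)(C)C(C)(C)C)C[C@H](C)CC/C=C(\C)CC/C=C(\C)CCCc1ccoc1
F5 | step 5 | 3-[2-(benzenesulfonyl)ethyl]furan | O=S(=O)(CCc1ccoc1)c1ccccc1
F6 | step 5 | 3-[(4E,8E)-2-(benzenesulfonyl)-4,8,12-trimethyltrideca-4,8,12-trien-1-yl]furan (racemic) | C=C(C)CC/C=C(\C)CC/C=C(\C)CC(Cc1ccoc1)S(=O)(=O)c1ccccc1
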